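**Plan**
Retrosynthesis: the two O–Si bonds are cut first, then ring C at the C4–C4a acyl–arene bond. The C3′–CH2 bond of the 3-methylbut-3-enyl chain, the C2–H/C3–H pair, the O1–C2 bond (phenol plus arylpropiolate) and the C8–prenyl bond follow.
Forward: ring A is made as a C-prenylated, bis-silylated phloroglucinol and ring B as a 3-bromo-4-methoxyphenylpropiolate. They are joined through O1, the enoate is hydrogenated, the side chain is coupled on, the ester is cleaved, and ring C is closed last.
Enabling feature: in ring A, C8 carries the prenyl group, so C4a is the only free carbon ortho to O1. It is ortho to the C5 oxygen and para to the C7 oxygen, and an acyl carbon held on O1–C2–C3 reaches it in a six-membered closure.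
Stereochemistry: the single stereocentre, C2 (S), comes from rhodium-catalysed asymmetric hydrogenation of the (Z)-β-aryloxy enoate and is only carried along afterwards.

Key step: step 9

Assumption: the conjugate addition is taken to favour the Z enoate, and the ligand enantiomer is taken to be the one that delivers hydrogen to the face that gives (S) at C2; the sense is checked in a test hydrogenation.

Step 1
Reactants: 1 phloroglucinol (benzene-1,3,5-triol); 2 1-bromo-3-methylbut-2-ene (prenyl bromide)
Product: 3 2-(3-methylbut-2-enyl)benzene-1,3,5-triol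
Conditions: 1 (3 equiv), DBU (1 equiv), THF, 0 °C → rt
Reagents that add atoms: none
Why: C-alkylation of the ambident phloroglucinol anion by the allylic bromide at one of three equivalent ring carbons, so that only one mono-C-prenyl isomer can form while the excess of triol holds back a second prenylation.

Step 2
Reactants: 3 2-(3-methylbut-2-enyl)benzene-1,3,5-triol
Product: 4 2-(3-methylbut-2-enyl)-3,5-bis(triisopropylsilyloxy)phenol
Conditions: i-Pr3SiCl (2.1 equiv), imidazole, DMF, 0 °C → rt
Reagents that add atoms: triisopropylsilyl chloride, CC(C)[Si](Cl)(C(C)C)C(C)C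
Why: Phenol O-silylation in which the unhindered hydroxyl para to the prenyl group reacts first and the second silyl group takes either of the two mirror-related hydroxyls next to the prenyl group, both giving the same phenol, while a third bulky silyl group beside the chain should enter only slowly.

Step 3
Reactants: 5 3-bromo-4-methoxybenzaldehyde
Product: 6 2-bromo-4-ethynyl-1-methoxybenzene
Conditions: dimethyl (1-diazo-2-oxopropyl)phosphonate, K2CO3, MeOH, rt
Reagents that add atoms: dimethyl (1-diazo-2-oxopropyl)phosphonate (Bestmann–Ohira reagent), COP(=O)(OC)C(=[N+]=[N-])C(C)=O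
Why: Seyferth–Gilbert homologation with the Bestmann–Ohira reagent turns the aryl aldehyde into the terminal alkyne under carbonate/methanol conditions that leave the aryl bromide alone.

Step 4
Reactants: 6 2-bromo-4-ethynyl-1-methoxybenzene
Product: 8 methyl 3-(3-bromo-4-methoxyphenyl)prop-2-ynoate, via lithium (3-bromo-4-methoxyphenyl)acetylide 7 (not isolated)
Conditions: LiN(SiMe3)2, THF, −78 °C; then ClCO2Me, −78 → 0 °C
Reagents that add atoms: methyl chloroformate, COC(=O)Cl
Why: The amide base deprotonates the terminal alkyne without the bromine–lithium exchange an alkyllithium would cause, and the acetylide is then C-acylated by the chloroformate (alkynoate synthesis).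

Step 5
Reactants: 4 2-(3-methylbut-2-enyl)-3,5-bis(triisopropylsilyloxy)phenol; 8 methyl 3-(3-bromo-4-methoxyphenyl)prop-2-ynoate
Product: 9 methyl (2Z)-3-(3-bromo-4-methoxyphenyl)-3-[2-(3-methylbut-2-enyl)-3,5-bis(triisopropylsilyloxy)phenoxy]prop-2-enoate
Conditions: K2CO3 (0.3 equiv), DMF, 50 °C; geometric isomers separated on silica
Reagents that add atoms: none
Why: Oxa-Michael addition of the phenoxide of 4 to the alkynoate with protonation anti to the incoming oxygen, a known entry to β-aryloxy cinnamates, run with substoichiometric carbonate at moderate temperature so that the aryl silyl ethers should not be attacked.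

Step 6
Reactants: 9 methyl (2Z)-3-(3-bromo-4-methoxyphenyl)-3-[2-(3-methylbut-2-enyl)-3,5-bis(triisopropylsilyloxy)phenoxy]prop-2-enoate
Product: 10 methyl (3S)-3-(3-bromo-4-methoxyphenyl)-3-[2-(3-methylbut-2-enyl)-3,5-bis(triisopropylsilyloxy)phenoxy]propanoate
Conditions: [Rh(nbd)2]BF4 (2 mol %), the Walphos ligand 1-{2-[2′-(dicyclohexylphosphino)phenyl]ferrocenyl}ethylbis[3,5-bis(trifluoromethyl)phenyl]phosphine (2.2 mol %) of the enantiomeric series that gives (3S)-10, H2 (20 bar), CH2Cl2, 35 °C
Reagents that add atoms: none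
Why: Rhodium-catalysed asymmetric hydrogenation of a β-aryloxy α,β-unsaturated ester, in which the ester carbonyl and the alkene bind the cationic monovalent rhodium–diphosphine complex and both hydrogens are delivered to one face, so that the chiral ligand fixes C2 as S, while the isolated trisubstituted prenyl alkene and the aryl bromide are not expected to be substrates for this catalyst.

Step 7
Reactants: 10 methyl (3S)-3-(3-bromo-4-methoxyphenyl)-3-[2-(3-methylbut-2-enyl)-3,5-bis(triisopropylsilyloxy)phenoxy]propanoate; 11 4-bromo-2-methylbut-1-ene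
Product: 13 methyl (3S)-3-[4-methoxy-3-(3-methylbut-3-enyl)phenyl]-3-[2-(3-methylbut-2-enyl)-3,5-bis(triisopropylsilyloxy)phenoxy]propanoate, via (3-methylbut-3-enyl)zinc bromide 12 (not isolated)
Conditions: 11, Zn dust, LiCl, THF, 50 °C; then 10, Pd(OAc)2 (2 mol %), SPhos (4 mol %), THF, rt → 40 °C
Reagents that add atoms: none
Why: Negishi coupling of a primary alkylzinc bromide, made by zinc insertion into the homoallylic bromide, with the aryl bromide on a zerovalent palladium–biarylphosphine catalyst that outruns β-hydride elimination, the ester, the silyl ethers and the C2 ether being inert to the organozinc so that C2 is untouched.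

Step 8
Reactants: 13 methyl (3S)-3-[4-methoxy-3-(3-methylbut-3-enyl)phenyl]-3-[2-(3-methylbut-2-enyl)-3,5-bis(triisopropylsilyloxy)phenoxy]propanoate
Product: 15 (3S)-3-[4-methoxy-3-(3-methylbut-3-enyl)phenyl]-3-[2-(3-methylbut-2-enyl)-3,5-bis(triisopropylsilyloxy)phenoxy]propanoic acid, via trimethylstannyl carboxylate 14 (not isolated)
Conditions: Me3SnOH (5 equiv), ClCH2CH2Cl, 70 °C; then 0.5 M aq HCl wash, 0 °C
Reagents that add atoms: trimethyltin hydroxide, C[Sn](C)(C)O
Why: Ester cleavage with trimethyltin hydroxide runs through a stannyl ester under essentially neutral conditions, so the hydroxide- or alkoxide-induced loss of the β-aryloxy group (E1cB) and the cleavage of the aryl silyl ethers are avoided and C2 keeps its configuration.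

Step 9
Reactants: 15 (3S)-3-[4-methoxy-3-(3-methylbut-3-enyl)phenyl]-3-[2-(3-methylbut-2-enyl)-3,5-bis(triisopropylsilyloxy)phenoxy]propanoic acid
Product: 17 (2S)-2-[4-methoxy-3-(3-methylbut-3-enyl)phenyl]-8-(3-methylbut-2-enyl)-5,7-bis(triisopropylsilyloxy)chroman-4-one, via acid chloride 16 (not isolated)
Conditions: 1-chloro-N,N,2-trimethylprop-1-en-1-amine (1.2 equiv), CH2Cl2, 0 °C; then 2,6-di-tert-butyl-4-methylpyridine (1.5 equiv), SnCl4 (1.2 equiv), CH2Cl2 (0.01 M), −78 °C; aq NaHCO3
Reagents that add atoms: none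
Why: The chloroenamine converts the acid into acid chloride 16 without releasing protic acid, SnCl4 abstracts chloride to give an acylium ion (or its tight complex), and C4a of ring A attacks it in an electrophilic aromatic substitution, the proton being taken up by the hindered pyridine. The closest known reaction type is the intramolecular Friedel–Crafts acylation of 3-aryloxypropanoic acids to chroman-4-ones. Ring C closes as a six-membered ring, exo with respect to the acylium C–O multiple bond and endo with respect to the C4a–C8a bond of the arene, which is the normal Friedel–Crafts mode. No stereocentre is formed, and C2 is a spectator because none of its bonds is made or broken. The step needs regioselectivity and retention at C2: C8 is blocked by the prenyl group and C6 lies para to O1, out of reach of the three-atom tether, so only C4a can react, and with O1 and the C5 oxygen ortho and the C7 oxygen para it should be nucleophilic enough to close at −78 °C. The low temperature, the absence of protic acid and the non-nucleophilic base are meant to keep the p-methoxybenzylic C2–O1 bond from ionizing and the two alkenes from being protonated.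

Step 10
Reactants: 17 (2S)-2-[4-methoxy-3-(3-methylbut-3-enyl)phenyl]-8-(3-methylbut-2-enyl)-5,7-bis(triisopropylsilyloxy)chroman-4-one
Product: 18 (2S)-5,7-dihydroxy-2-[4-methoxy-3-(3-methylbut-3-enyl)phenyl]-8-(3-methylbut-2-enyl)chroman-4-one (CNP0286775.1)
Conditions: Bu4NF (2.5 equiv), AcOH (2.5 equiv), THF, 0 °C
Reagents that add atoms: none
Why: Fluoride cleaves both aryl O–Si bonds (silyl ether deprotection driven by the Si–F bond) while the acetic acid buffer keeps the medium from turning basic, which would open the flavanone to the chalcone by retro-oxa-Michael reaction and racemize C2, and both alkenes are inert.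

**Compound list**
1 | phloroglucinol (benzene-1,3,5-triol) | Oc1cc(O)cc(O)c1 | starting material
2 | 1-bromo-3-methylbut-2-ene (prenyl bromide) | CC(C)=CCBr | starting material
3 | 2-(3-methylbut-2-enyl)benzene-1,3,5-triol | CC(C)=CCc1c(O)cc(O)cc1O | intermediate
4 | 2-(3-methylbut-2-enyl)-3,5-bis(triisopropylsilyloxy)phenol | CC(C)=CCc1c(O)cc(O[Si](C(C)C)(C(C)C)C(C)C)cc1O[Si](C(C)C)(C(C)C)C(C)C | intermediate
5 | 3-bromo-4-methoxybenzaldehyde | COc1ccc(C=O)cc1Br | starting material
6 | 2-bromo-4-ethynyl-1-methoxybenzene | COc1ccc(C#C)cc1Br | intermediate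
7 | lithium (3-bromo-4-methoxyphenyl)acetylide | [Li]C#Cc1ccc(OC)c(Br)c1 | intermediate (not isolated)
8 | methyl 3-(3-bromo-4-methoxyphenyl)prop-2-ynoate | COC(=O)C#Cc1ccc(OC)c(Br)c1 | intermediate
9 | methyl (2Z)-3-(3-bromo-4-methoxyphenyl)-3-[2-(3-methylbut-2-enyl)-3,5-bis(triisopropylsilyloxy)phenoxy]prop-2-enoate | COC(=O)/C=C(\Oc1cc(O[Si](C(C)C)(C(C)C)C(C)C)cc(O[Si](C(C)C)(C(C)C)C(C)C)c1CC=C(C)C)c1ccc(OC)c(Br)c1 | intermediate
10 | methyl (3S)-3-(3-bromo-4-methoxyphenyl)-3-[2-(3-methylbut-2-enyl)-3,5-bis(triisopropylsilyloxy)phenoxy]propanoate | COC(=O)C[C@H](Oc1cc(O[Si](C(C)C)(C(C)C)C(C)C)cc(O[Si](C(C)C)(C(C)C)C(C)C)c1CC=C(C)C)c1ccc(OC)c(Br)c1 | intermediate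
11 | 4-bromo-2-methylbut-1-ene | C=C(C)CCBr | starting material
12 | (3-methylbut-3-enyl)zinc bromide | C=C(C)CC[Zn]Br | intermediate (not isolated)
13 | methyl (3S)-3-[4-methoxy-3-(3-methylbut-3-enyl)phenyl]-3-[2-(3-methylbut-2-enyl)-3,5-bis(triisopropylsilyloxy)phenoxy]propanoate | COC(=O)C[C@H](Oc1cc(O[Si](C(C)C)(C(C)C)C(C)C)cc(O[Si](C(C)C)(C(C)C)C(C)C)c1CC=C(C)C)c1ccc(OC)c(CCC(C)=C)c1 | intermediate
14 | trimethylstannyl (3S)-3-[4-methoxy-3-(3-methylbut-3-enyl)phenyl]-3-[2-(3-methylbut-2-enyl)-3,5-bis(triisopropylsilyloxy)phenoxy]propanoate | C[Sn](C)(C)OC(=O)C[C@H](Oc1cc(O[Si](C(C)C)(C(C)C)C(C)C)cc(O[Si](C(C)C)(C(C)C)C(C)C)c1CC=C(C)C)c1ccc(OC)c(CCC(C)=C)c1 | intermediate (not isolated)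
15 | (3S)-3-[4-methoxy-3-(3-methylbut-3-enyl)phenyl]-3-[2-(3-methylbut-2-enyl)-3,5-bis(triisopropylsilyloxy)phenoxy]propanoic acid | OC(=O)C[C@H](Oc1cc(O[Si](C(C)C)(C(C)C)C(C)C)cc(O[Si](C(C)C)(C(C)C)C(C)C)c1CC=C(C)C)c1ccc(OC)c(CCC(C)=C)c1 | intermediate
16 | (3S)-3-[4-methoxy-3-(3-methylbut-3-enyl)phenyl]-3-[2-(3-methylbut-2-enyl)-3,5-bis(triisopropylsilyloxy)phenoxy]propanoyl chloride | ClC(=O)C[C@H](Oc1cc(O[Si](C(C)C)(C(C)C)C(C)C)cc(O[Si](C(C)C)(C(C)C)C(C)C)c1CC=C(C)C)c1ccc(OC)c(CCC(C)=C)c1 | intermediate (not isolated)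
17 | (2S)-2-[4-methoxy-3-(3-methylbut-3-enyl)phenyl]-8-(3-methylbut-2-enyl)-5,7-bis(triisopropylsilyloxy)chroman-4-one | C=C(C)CCc1cc([C@@H]2CC(=O)c3c(O[Si](C(C)C)(C(C)C)C(C)C)cc(O[Si](C(C)C)(C(C)C)C(C)C)c(CC=C(C)C)c3O2)ccc1OC | intermediate
18 | (2S)-5,7-dihydroxy-2-[4-methoxy-3-(3-methylbut-3-enyl)phenyl]-8-(3-methylbut-2-enyl)chroman-4-one | C=C(C)CCc1cc([C@@H]2CC(=O)c3c(O)cc(O)c(CC=C(C)C)c3O2)ccc1OC | target

Total step count: 10.
Longest linear sequence: 8 steps (steps 3 to 10 from 5; equally steps 1, 2 and 5 to 10 from 1).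

**Steps most likely to fail**

Step 6. The β-carbon carries two bulky aryl-type groups, so hydrogen uptake may be slow and facial discrimination poor. Any residual geometric isomer would erode the selectivity, and the prenyl alkene may begin to be saturated at the pressure needed. The fallback sets out from 8 and 4 and comes back at 10. Gold-catalysed hydration of the ynoate ((Ph3P)AuCl, AgOSO2CF3, aqueous 1,4-dioxane) should give methyl 3-(3-bromo-4-methoxyphenyl)-3-oxopropanoate F1. Asymmetric transfer hydrogenation with RuCl[(R,R)-TsDPEN](p-cymene) in HCO2H/Et3N should reduce it to methyl (3R)-3-(3-bromo-4-methoxyphenyl)-3-hydroxypropanoate F2. A Mitsunobu reaction of F2 with 4 (PPh3, diisopropyl azodicarboxylate, toluene, −20 °C) would then form the O1–C2 bond with inversion and deliver 10. The bromine next to the methoxy group tempers ionization of the activated carbinol, but the enantiomeric purity of 10 would have to be checked.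

Step 9. The Lewis acid may ionize the p-methoxybenzylic C2–O1 bond, which would racemize C2 or detach ring A. The aryloxide may also be lost by β-elimination from the activated acyl group, or the silyl group peri to the new ketone may be stripped. The fallback sets out from 15 and comes back at 17, keeping the C4–C4a closure but changing the electrophile to an activated amide with no metal Lewis acid. 15 is coupled with dimethylamine (N,N′-dicyclohexylcarbodiimide, HOBt, CH2Cl2) to give (3S)-N,N-dimethyl-3-[4-methoxy-3-(3-methylbut-3-enyl)phenyl]-3-[2-(3-methylbut-2-enyl)-3,5-bis(triisopropylsilyloxy)phenoxy]propanamide F3. Triflic anhydride and 2-fluoropyridine in CH2Cl2 at −78 °C should convert it into the O-triflyl iminium triflate F4. On warming to 0 °C, C4a should attack F4 in a Vilsmeier–Haack-type closure to give the chroman-4-iminium triflate F5. Aqueous NaHCO3 then hydrolyses F5 to 17.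

Step 5. The hindered phenoxide may add only slowly to the electron-rich alkynoate. At the temperature then needed, carbonate may transfer or cleave the aryl silyl groups, and the geometric isomers may prove hard to separate. The fallback sets out from 7 and 4 and comes back at 9. The acetylide 7 is quenched with N,N-dimethylformamide instead of the chloroformate (buffered aqueous NH4Cl work-up) to give 3-(3-bromo-4-methoxyphenyl)prop-2-ynal F6. This much more electrophilic acceptor should take up 4 at 0 °C under catalytic 1,4-diazabicyclo[2.2.2]octane in CH2Cl2, with no phenoxide salt present, to give (2Z)-3-(3-bromo-4-methoxyphenyl)-3-[2-(3-methylbut-2-enyl)-3,5-bis(triisopropylsilyloxy)phenoxy]prop-2-enal F7. Pinnick oxidation (NaClO2, NaH2PO4, excess 2-methylbut-2-ene, t-BuOH/H2O) should give (2Z)-3-(3-bromo-4-methoxyphenyl)-3-[2-(3-methylbut-2-enyl)-3,5-bis(triisopropylsilyloxy)phenoxy]prop-2-enoic acid F8. Trimethylsilyldiazomethane in MeOH/toluene then methylates F8 to 9.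

**Further compounds**
F1 | step 6 | methyl 3-(3-bromo-4-methoxyphenyl)-3-oxopropanoate | COC(=O)CC(=O)c1ccc(OC)c(Br)c1
F2 | step 6 | methyl (3R)-3-(3-bromo-4-methoxyphenyl)-3-hydroxypropanoate | COC(=O)C[C@@H](O)c1ccc(OC)c(Br)c1
F3 | step 9 | (3S)-N,N-dimethyl-3-[4-methoxy-3-(3-methylbut-3-enyl)phenyl]-3-[2-(3-methylbut-2-enyl)-3,5-bis(triisopropylsilyloxy)phenoxy]propanamide | CN(C)C(=O)C[C@H](Oc1cc(O[Si](C(C)C)(C(C)C)C(C)C)cc(O[Si](C(C)C)(C(C)C)C(C)C)c1CC=C(C)C)c1ccc(OC)c(CCC(C)=C)c1
F4 | step 9 | (3S)-1-(dimethyliminio)-3-[4-methoxy-3-(3-methylbut-3-enyl)phenyl]-3-[2-(3-methylbut-2-enyl)-3,5-bis(triisopropylsilyloxy)phenoxy]propyl trifluoromethanesulfonate, triflate salt (not isolated) | C[N+](C)=C(OS(=O)(=O)C(F)(F)F)C[C@H](Oc1cc(O[Si](C(C)C)(C(C)C)C(C)C)cc(O[Si](C(C)C)(C(C)C)C(C)C)c1CC=C(C)C)c1ccc(OC)c(CCC(C)=C)c1.[O-]S(=O)(=O)C(F)(F)F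
F5 | step 9 | (2S)-N,N-dimethyl-2-[4-methoxy-3-(3-methylbut-3-enyl)phenyl]-8-(3-methylbut-2-enyl)-5,7-bis(triisopropylsilyloxy)chroman-4-iminium triflate (not isolated) | C=C(C)CCc1cc([C@@H]2CC(=[N+](C)C)c3c(O[Si](C(C)C)(C(C)C)C(C)C)cc(O[Si](C(C)C)(C(C)C)C(C)C)c(CC=C(C)C)c3O2)ccc1OC.[O-]S(=O)(=O)C(F)(F)F
F6 | step 5 | 3-(3-bromo-4-methoxyphenyl)prop-2-ynal | O=CC#Cc1ccc(OC)c(Br)c1
F7 | step 5 | (2Z)-3-(3-bromo-4-methoxyphenyl)-3-[2-(3-methylbut-2-enyl)-3,5-bis(triisopropylsilyloxy)phenoxy]prop-2-enal | O=C/C=C(\Oc1cc(O[Si](C(C)C)(C(C)C)C(C)C)cc(O[Si](C(C)C)(C(C)C)C(C)C)c1CC=C(C)C)c1ccc(OC)c(Br)c1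
F8 | step 5 | (2Z)-3-(3-bromo-4-methoxyphenyl)-3-[2-(3-methylbut-2-enyl)-3,5-bis(triisopropylsilyloxy)phenoxy]prop-2-enoic acid | OC(=O)/C=C(\Oc1cc(O[Si](C(C)C)(C(C)C)C(C)C)cc(O[Si](C(C)C)(C(C)C)C(C)C)c1CC=C(C)C)c1ccc(OC)c(Br)c1
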